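**Plan**
- Target: guibourtinidol-(4α→6)-afzelechin. Upper flavan unit 2R,3S,4S (2,3-trans-3,4-trans), lower unit 2R,3S, joined C4(upper)–C6(lower).
- Retrosynthesis: first the C3–OH of the upper ring C (hydroboration of a flav-2-ene), then O1–C2 and C4a–C4 together (resorcinol plus an enone), then the enone C=C (Claisen–Schmidt), then the C6–CHO bond on afzelechin.
- Enabling feature: upper ring A is a resorcinol whose C4a is ortho to O1 and para to the 7-OH; C4 is benzylic to the phloroglucinol-type ring A of the lower unit and C2 is benzylic to ring B. Resorcinol can therefore act as a C,O-bisnucleophile toward an enone whose β-carbon becomes C4 and whose carbonyl carbon becomes C2.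
- Forward: the lower chroman comes intact from (+)-afzelechin (benzylation, bromine block at C8, formylation at C6, chalcone). Ring C of the upper unit is then closed onto resorcinol in one operation, followed by hydroboration and global hydrogenolysis.
- Stereochemistry: lower 2R,3S from afzelechin; C4 (S) from a chiral Brønsted acid in the annulation; C3 (S) and C2 (R) relayed from C4 by syn hydroboration anti to the C4 aryl group.

Key step: step 6

Assumption: (+)-afzelechin is bought from a natural-product supplier, and the (R)-catalyst of step 6 is taken to give the 4S centre (the antipode is equally available and would be used if the sense of induction proved opposite).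

Abbreviation used in names: Ar* = (2R,3S)-3,5,7-tris(benzyloxy)-2-[4-(benzyloxy)phenyl]-8-bromochroman-6-yl.

**Route**

Step 1
Reactants: 1 (+)-afzelechin, (2R,3S)-2-(4-hydroxyphenyl)chromane-3,5,7-triol
Product: 2 (2R,3S)-5,7-bis(benzyloxy)-2-[4-(benzyloxy)phenyl]chroman-3-ol
Conditions: BnBr (3.3 equiv), K2CO3, DMF, 0 °C to rt
Reagents that add atoms: benzyl bromide BrCc1ccccc1
Why: Williamson etherification in which carbonate deprotonates only the three phenols, so the secondary 3-OH stays free and no stereocentre is touched; benzyl is chosen because all such groups fall in the final hydrogenolysis.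

Step 2
Reactants: 2 (2R,3S)-5,7-bis(benzyloxy)-2-[4-(benzyloxy)phenyl]chroman-3-ol
Product: 3 (2R,3S)-3,5,7-tris(benzyloxy)-2-[4-(benzyloxy)phenyl]chromane
Conditions: NaH, BnBr, DMF, 0 °C to rt
Reagents that add atoms: benzyl bromide BrCc1ccccc1
Why: Williamson etherification of the remaining secondary alcohol through its sodium alkoxide, safe for C2 because no free phenol is left to open ring C through a quinone methide; the ether keeps the alcohol out of the Vilsmeier step.

Step 3
Reactants: 3 (2R,3S)-3,5,7-tris(benzyloxy)-2-[4-(benzyloxy)phenyl]chromane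
Product: 4 (2R,3S)-3,5,7-tris(benzyloxy)-2-[4-(benzyloxy)phenyl]-8-bromochromane
Conditions: NBS (1.05 equiv), CH2Cl2, −78 °C to 0 °C
Reagents that add atoms: N-bromosuccinimide O=C1CCC(=O)N1Br
Why: Electrophilic aromatic bromination of the phloroglucinol-triether ring A, which reacts far ahead of ring B and at C8 in preference to C6 (flanked by two benzyloxy groups), the known regiochemistry for benzylated flavan-3-ols; the bromine blocks C8 and is removed in the last step.

Step 4
Reactants: 4 (2R,3S)-3,5,7-tris(benzyloxy)-2-[4-(benzyloxy)phenyl]-8-bromochromane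
Product: 6 (2R,3S)-3,5,7-tris(benzyloxy)-2-[4-(benzyloxy)phenyl]-8-bromochromane-6-carbaldehyde, via iminium chloride 5 (not isolated)
Conditions: POCl3, DMF, 0 °C to 70 °C; then aq NaOAc, rt
Reagents that add atoms: N,N-dimethylformamide CN(C)C=O; water O
Why: Vilsmeier–Haack formylation at C6, the only free position of the activated ring A and of the same type as the position formylated in 1,3,5-trialkoxybenzenes; the iminium salt is hydrolysed on work-up and no stereocentre is involved.

Step 5
Reactants: 6 (2R,3S)-3,5,7-tris(benzyloxy)-2-[4-(benzyloxy)phenyl]-8-bromochromane-6-carbaldehyde; 7 1-[4-(benzyloxy)phenyl]ethanone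
Product: 9 (E)-3-Ar*-1-[4-(benzyloxy)phenyl]prop-2-en-1-one, via aldol adduct 8 (not isolated)
Conditions: KOH, EtOH/THF, rt
Reagents that add atoms: none
Why: Claisen–Schmidt condensation (aldol addition, then E1cB dehydration) of a non-enolisable 2,6-dialkoxybenzaldehyde with an aryl methyl ketone, which gives the conjugated E-alkene as the thermodynamic product.

Step 6
Reactants: 9 (E)-3-Ar*-1-[4-(benzyloxy)phenyl]prop-2-en-1-one; 10 resorcinol (benzene-1,3-diol)
Product: 13 (4S)-2-[4-(benzyloxy)phenyl]-4-Ar*-4H-chromen-7-ol, via Friedel–Crafts ketone 11 (not isolated), via cyclic hemiketal 12 (not isolated)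
Conditions: (R)-3,3'-bis(2,4,6-triisopropylphenyl)-1,1'-binaphthyl-2,2'-diyl N-triflylphosphoramide (10 mol %), resorcinol (3 equiv), CH2Cl2/toluene, 5 Å MS, −20 °C to rt, then 40 °C, one pot
Reagents that add atoms: none
Why: Proposed new method: the strong chiral Brønsted acid protonates the enone carbonyl of 9 to a hydroxyallyl cation whose charge sits on the β-carbon (future C4) and is delocalised into the 5,7-dioxygenated ring A of the lower unit; resorcinol attacks this carbon through its C4 position (ortho to one hydroxyl, para to the other) to form the C4a–C4 bond (ketone 11), the ortho hydroxyl adds to the carbonyl carbon (future C2) to form O1–C2 (hemiketal 12), and acid-catalysed loss of water, pulled by the sieves, leaves the conjugated enol ether 13. The closest known reaction types are the acid-catalysed Friedel–Crafts conjugate addition/cyclodehydration of electron-rich phenols and naphthols with chalcones to 2,4-diaryl-4H-chromenes and the chiral phosphoric acid-catalysed Friedel–Crafts/hemiketalisation of naphthols with activated enones and quinone methides; new here is catalyst control on a simple β-(2,6-dialkoxyaryl) aryl enone that carries a remote chiral unit. Ring C closes by 6-exo-trig attack of the phenol oxygen on the ketone carbonyl, the whole being a formal (3+3) annulation of a C,O-1,3-bisnucleophile with a 1,3-bielectrophile. The single new stereocentre, C4, is fixed in the C–C bond-forming step by the chiral phosphoramide anion, which is hydrogen-bonded both to the protonated carbonyl and to the resorcinol hydroxyl next to the attacking carbon and so leaves one face of the s-cis enone open; the stereocentres of the lower unit are too remote to compete, so control is by the reagent and any 4-epimer is a separable diastereomer. The step needs site selectivity for C4 of resorcinol over C2 and oxygen (hydrogen-bond-directed ortho delivery, sterics, reversible oxa-Michael addition), mono-alkylation (excess resorcinol) and chemoselectivity against flavylium formation or aryl loss (both ortho oxygens of the lower ring A are benzylated and the acid is catalytic and used cold).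

Step 7
Reactants: 13 (4S)-2-[4-(benzyloxy)phenyl]-4-Ar*-4H-chromen-7-ol
Product: 15 (2R,3S,4S)-2-[4-(benzyloxy)phenyl]-4-Ar*-chromane-3,7-diol, via C3-alkylborane 14 (not isolated)
Conditions: BH3·THF (4 equiv), THF, 0 °C to rt; then NaOH, H2O2, 0 °C
Reagents that add atoms: hydrogen peroxide OO
Why: Hydroboration–oxidation of the enol ether, in which boron goes to C3 (β-carbon of the enol ether and the non-benzylic terminus) and hydrogen to C2 by syn addition on the face opposite the pseudo-axial C4 aryl group and the C–B bond is oxidised with retention, so that C3 (S, hydroxyl trans to the C4 aryl) and C2 (R, aryl cis to the C4 aryl) are both relayed from C4; the first equivalent of borane is consumed by the phenol.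

Step 8
Reactants: 15 (2R,3S,4S)-2-[4-(benzyloxy)phenyl]-4-Ar*-chromane-3,7-diol
Product: 16 (2R,3S,4S)-2-(4-hydroxyphenyl)-4-[(2R,3S)-3,5,7-trihydroxy-2-(4-hydroxyphenyl)chroman-6-yl]chromane-3,7-diol
Conditions: H2 (1 atm), Pd(OH)2/C, NaHCO3 (1.2 equiv), THF/MeOH, rt
Reagents that add atoms: none
Why: Catalytic hydrogenolysis cleaves the five benzyl ethers and the C8–Br bond in one operation, while the ring C–O bonds and the diaryl-substituted C4–H of the flavan units, which tolerate these conditions in benzylated proanthocyanidins, stay intact; hydrogen carbonate takes up HBr and no stereocentre is affected.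

**Compound list**
1 | (+)-afzelechin | O[C@H]1Cc2c(O)cc(O)cc2O[C@@H]1c1ccc(O)cc1 | starting material
2 | (2R,3S)-5,7-bis(benzyloxy)-2-[4-(benzyloxy)phenyl]chroman-3-ol | O[C@H]1Cc2c(OCc3ccccc3)cc(OCc3ccccc3)cc2O[C@@H]1c1ccc(OCc2ccccc2)cc1 | intermediate
3 | (2R,3S)-3,5,7-tris(benzyloxy)-2-[4-(benzyloxy)phenyl]chromane | O(Cc1ccccc1)[C@H]1Cc2c(OCc3ccccc3)cc(OCc3ccccc3)cc2O[C@@H]1c1ccc(OCc2ccccc2)cc1 | intermediate
4 | (2R,3S)-3,5,7-tris(benzyloxy)-2-[4-(benzyloxy)phenyl]-8-bromochromane | O(Cc1ccccc1)[C@H]1Cc2c(OCc3ccccc3)cc(OCc3ccccc3)c(Br)c2O[C@@H]1c1ccc(OCc2ccccc2)cc1 | intermediate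
5 | N-(Ar*-methylidene)-N-methylmethanaminium chloride (Vilsmeier iminium salt) | O(Cc1ccccc1)[C@H]1Cc2c(OCc3ccccc3)c(C=[N+](C)C)c(OCc3ccccc3)c(Br)c2O[C@@H]1c1ccc(OCc2ccccc2)cc1.[Cl-] | intermediate
6 | (2R,3S)-3,5,7-tris(benzyloxy)-2-[4-(benzyloxy)phenyl]-8-bromochromane-6-carbaldehyde | O(Cc1ccccc1)[C@H]1Cc2c(OCc3ccccc3)c(C=O)c(OCc3ccccc3)c(Br)c2O[C@@H]1c1ccc(OCc2ccccc2)cc1 | intermediate
7 | 1-[4-(benzyloxy)phenyl]ethanone | CC(=O)c1ccc(OCc2ccccc2)cc1 | starting material
8 | 3-hydroxy-3-Ar*-1-[4-(benzyloxy)phenyl]propan-1-one (carbinol epimers) | O(Cc1ccccc1)[C@H]1Cc2c(OCc3ccccc3)c(C(O)CC(=O)c3ccc(OCc4ccccc4)cc3)c(OCc3ccccc3)c(Br)c2O[C@@H]1c1ccc(OCc2ccccc2)cc1 | intermediate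
9 | (E)-3-Ar*-1-[4-(benzyloxy)phenyl]prop-2-en-1-one | O(Cc1ccccc1)[C@H]1Cc2c(OCc3ccccc3)c(/C=C/C(=O)c3ccc(OCc4ccccc4)cc3)c(OCc3ccccc3)c(Br)c2O[C@@H]1c1ccc(OCc2ccccc2)cc1 | intermediate
10 | resorcinol | Oc1cccc(O)c1 | starting material
11 | (3S)-3-(2,4-dihydroxyphenyl)-3-Ar*-1-[4-(benzyloxy)phenyl]propan-1-one | O=C(C[C@H](c3c(OCc5ccccc5)c(Br)c4c(c3OCc5ccccc5)C[C@H](OCc5ccccc5)[C@@H](c5ccc(OCc6ccccc6)cc5)O4)c2ccc(O)cc2O)c1ccc(OCc2ccccc2)cc1 | intermediate
12 | (4S)-2-[4-(benzyloxy)phenyl]-4-Ar*-chromane-2,7-diol (C2 anomers) | OC1(C[C@H](c3c(OCc5ccccc5)c(Br)c4c(c3OCc5ccccc5)C[C@H](OCc5ccccc5)[C@@H](c5ccc(OCc6ccccc6)cc5)O4)c2ccc(O)cc2O1)c1ccc(OCc2ccccc2)cc1 | intermediate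
13 | (4S)-2-[4-(benzyloxy)phenyl]-4-Ar*-4H-chromen-7-ol | C1(=C[C@H](c3c(OCc5ccccc5)c(Br)c4c(c3OCc5ccccc5)C[C@H](OCc5ccccc5)[C@@H](c5ccc(OCc6ccccc6)cc5)O4)c2ccc(O)cc2O1)c1ccc(OCc2ccccc2)cc1 | intermediate
14 | 3-boranyl-7-(boranyloxy) adduct of 13 (boron at C3 trans to both aryl groups, 2,4-cis-diaryl) | O(Cc7ccccc7)c1ccc([C@H]2Oc3cc(OB)ccc3[C@@H](c3c(OCc5ccccc5)c(Br)c4c(c3OCc5ccccc5)C[C@H](OCc5ccccc5)[C@@H](c5ccc(OCc6ccccc6)cc5)O4)[C@@H]2B)cc1 | intermediate
15 | (2R,3S,4S)-2-[4-(benzyloxy)phenyl]-4-Ar*-chromane-3,7-diol | O(Cc7ccccc7)c1ccc([C@H]2Oc3cc(O)ccc3[C@@H](c3c(OCc5ccccc5)c(Br)c4c(c3OCc5ccccc5)C[C@H](OCc5ccccc5)[C@@H](c5ccc(OCc6ccccc6)cc5)O4)[C@@H]2O)cc1 | intermediate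
16 | (2R,3S,4S)-2-(4-hydroxyphenyl)-4-[(2R,3S)-3,5,7-trihydroxy-2-(4-hydroxyphenyl)chroman-6-yl]chromane-3,7-diol | Oc1ccc([C@H]2Oc3cc(O)ccc3[C@@H](c3c(O)cc4c(c3O)C[C@H](O)[C@@H](c3ccc(O)cc3)O4)[C@@H]2O)cc1 | target

**Count and risks**
Total step count: 8. Longest linear sequence: 8 steps (from 1).

Steps most likely to fail:

1. Step 6. The enone carries donors at both ends and a doubly ortho-substituted β-aryl group, so conjugate addition may be slow or reversible, and facial control by the catalyst may be poor. Fallback from 9 back to 13: the resorcinol ring is introduced as a carbanion. Commercial 4-bromoresorcinol is protected (MOMCl, iPr2NEt, CH2Cl2) to give 1-bromo-2,4-bis(methoxymethoxy)benzene F1. Mg in THF converts it into [2,4-bis(methoxymethoxy)phenyl]magnesium bromide F2. Its conjugate addition to 9 (CuBr·SMe2 cat., Me3SiCl, THF, −40 °C, aqueous work-up) should give the β,β-diaryl ketone 3-[2,4-bis(methoxymethoxy)phenyl]-3-Ar*-1-[4-(benzyloxy)phenyl]propan-1-one F3 as a mixture of C4 epimers. HCl in MeOH/THF followed by PPTS in warm toluene removes both MOM groups and cyclodehydrates to 13 and its C4 epimer (4R)-2-[4-(benzyloxy)phenyl]-4-Ar*-4H-chromen-7-ol F4. These are diastereomers and are separated by chromatography; the route is rejoined at 13.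

2. Step 7. The β-alkoxyborane may eliminate with opening of ring C, or discrimination between the two faces of the enol ether may be incomplete. Fallback from 13 to 15: oxygen is introduced by epoxidation. Dimethyldioxirane in acetone/MeOH at −40 °C should epoxidise the enol ether anti to the C4 aryl group, and methanol opens the epoxide at the ketal carbon to give the 2-methoxy ketal (3S,4S)-2-[4-(benzyloxy)phenyl]-2-methoxy-4-Ar*-chromane-3,7-diol F5. Ionic reduction (Et3SiH, BF3·OEt2, CH2Cl2, −78 °C) through the C2 oxocarbenium ion, with hydride delivered anti to the C4 aryl group, should give 15.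

3. Step 4. Formylation at the doubly flanked C6 may stall, and benzyl ethers may begin to cleave at the temperature then required. Fallback from 4 to 6: the carbon is introduced through a metal. NIS with catalytic CF3CO2H (MeCN/CH2Cl2, 0 °C) iodinates C6 to give (2R,3S)-3,5,7-tris(benzyloxy)-2-[4-(benzyloxy)phenyl]-8-bromo-6-iodochromane F6. Selective iodine–magnesium exchange with iPrMgCl·LiCl (THF, −40 °C, bromide untouched) gives the arylmagnesium chloride F7, which is quenched with DMF and worked up with aqueous NH4Cl to give 6.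

**Further compounds**
F1 | step 6 | 1-bromo-2,4-bis(methoxymethoxy)benzene | COCOc1ccc(Br)c(OCOC)c1
F2 | step 6 | [2,4-bis(methoxymethoxy)phenyl]magnesium bromide | COCOc1ccc([Mg]Br)c(OCOC)c1
F3 | step 6 | 3-[2,4-bis(methoxymethoxy)phenyl]-3-Ar*-1-[4-(benzyloxy)phenyl]propan-1-one (C3 epimers) | O=C(CC(c3c(OCc5ccccc5)c(Br)c4c(c3OCc5ccccc5)C[C@H](OCc5ccccc5)[C@@H](c5ccc(OCc6ccccc6)cc5)O4)c2ccc(OCOC)cc2OCOC)c1ccc(OCc2ccccc2)cc1
F4 | step 6 | (4R)-2-[4-(benzyloxy)phenyl]-4-Ar*-4H-chromen-7-ol | C1(=C[C@@H](c3c(OCc5ccccc5)c(Br)c4c(c3OCc5ccccc5)C[C@H](OCc5ccccc5)[C@@H](c5ccc(OCc6ccccc6)cc5)O4)c2ccc(O)cc2O1)c1ccc(OCc2ccccc2)cc1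
F5 | step 7 | (3S,4S)-2-[4-(benzyloxy)phenyl]-2-methoxy-4-Ar*-chromane-3,7-diol (C2 anomers) | O(Cc7ccccc7)c1ccc(C2(OC)Oc3cc(O)ccc3[C@@H](c3c(OCc5ccccc5)c(Br)c4c(c3OCc5ccccc5)C[C@H](OCc5ccccc5)[C@@H](c5ccc(OCc6ccccc6)cc5)O4)[C@@H]2O)cc1
F6 | step 4 | (2R,3S)-3,5,7-tris(benzyloxy)-2-[4-(benzyloxy)phenyl]-8-bromo-6-iodochromane | O(Cc1ccccc1)[C@H]1Cc2c(OCc3ccccc3)c(I)c(OCc3ccccc3)c(Br)c2O[C@@H]1c1ccc(OCc2ccccc2)cc1
F7 | step 4 | [(2R,3S)-3,5,7-tris(benzyloxy)-2-[4-(benzyloxy)phenyl]-8-bromochroman-6-yl]magnesium chloride | O(Cc1ccccc1)[C@H]1Cc2c(OCc3ccccc3)c([Mg]Cl)c(OCc3ccccc3)c(Br)c2O[C@@H]1c1ccc(OCc2ccccc2)cc1
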